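If links fade at a rate that does not follow concentration, a single fraction read from the earlier runs can be carried to the new flasks.

| flask | first end groups | second end groups | third end groups | remark | time |
|---|---|---|---|---|---|
| south | 0.50 M | 0.98 equiv | 1 equiv | run made earlier |  |
| north | 0.25 M | 0.98 equiv | 1 equiv | run made earlier |  |
| north-east | 0.38 M | 0.98 equiv | 1 equiv | run made earlier |  |
| Saturday's | 0.50 M | 0.980 equiv | 1.00 equiv | everything together at the start | 3.0 d |
| Tuesday's | 0.50 M | 0.980 equiv | 1.00 equiv (in portions, 2, over 2.5 d) | first portion at the start, last at 2.5 d | 3.0 d |
| Thursday's | 0.50 M | 0.980 equiv | 1.00 equiv (fed, over 2.5 d) | all else is in the flask from the start; the feed brings no volume worth counting | 3.0 d |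
| Sunday's | 0.50 M (fed, over 2.5 d) | 0.980 equiv | 1.00 equiv | all else is in the flask from the start; the feed brings no volume worth counting | 3.0 d |

south run (percent of the first end groups charged)

| time / h | links / % | first end groups / % |
|---|---|---|
| 4.00 | 46.6 | 52.5 |
| 10.0 | 44.3 | 52.9 |
| 20.0 | 41.6 | 51.1 |
| 30.0 | 42.3 | 53.9 |
| 40.0 | 42.7 | 52.7 |

north run (percent of the first end groups charged)

| time / d | links / % | first end groups / % |
|---|---|---|
| 0.625 | 43.6 | 53.0 |
| 1.25 | 41.3 | 52.1 |
| 2.00 | 39.6 | 53.2 |
| 3.00 | 36.0 | 52.8 |
| 4.00 | 30.4 | 51.7 |

north-east run (percent of the first end groups charged)

| time / d | links / % | first end groups / % |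
|---|---|---|
| 0.250 | 45.9 | 52.7 |
| 0.500 | 44.9 | 51.9 |
| 1.04 | 40.0 | 52.7 |
| 2.08 | 39.0 | 51.8 |
| 4.00 | 30.8 | 51.0 |

(each reading ± 1 percentage point)

* which flask leads in amount of links, in percent of the first end groups charged ("all alike" within 1.5 percentage points) (Saturday's / Tuesday's / Thursday's / Sunday's / all alike)
* how much links is there at the end, in percent of the first end groups charged: Saturday's
* how much links is there at the end, in percent of the first end groups charged: Tuesday's
* how much links is there at the end, in percent of the first end groups charged: Thursday's
* how much links is there at the end, in percent of the first end groups charged: Sunday's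

Does the fade follow concentration? At 4.00 d the north run, at 0.25 M, reads 30.4% links and the north-east run, at 0.38 M, reads 30.8%, a gap inside the scatter of 1 percentage point, so the fade reads as first order.

How much survives to the asked time? First end groups in the north run stay flat within the scatter, so fading links are read as not returning them, and the first end groups lost are taken as the links made, on average 47.4% of the charge. The reading at 3.00 d is 36.0%. That gives φ = 0.759: the survival fraction, links standing at 3.0 d over links made. At another time t it becomes φ raised to t/3.0 days. It rests on one reading and carries that reading's scatter.

How much is made in each flask? Second end groups, at 0.980 equiv, are the limiting reagent against first and third end groups together. First end groups in the south run are flat by 4.00 h, and a steady feed brings 6.67% of its charge in that span.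

Taking the same span, my reckoning is as follows. Thursday's flask reckons to between 91.3% and 98.0% links made, so to 69.3% to 74.4% at the end. Sunday's flask reckons to below 5.06%. For Saturday's flask the reckoning takes over the north run's reading of 36.0%. In the north run links made are 47.4% against 50.6% taken by third end groups, so the pull is close to even. Tuesday's first portion then reckons to 65.3% links made, which gives 49.6% at the end. Tuesday's last portion comes at 2.5 d, later than that span, so the reckoning gives it no links. Thursday's leads in this reckoning, its low end being higher than the figures of the other flasks.

The forecast gives 35%, 47%, 70% and 1.5% for Saturday's, Tuesday's, Thursday's and Sunday's, with Thursday's leading, and notes: “Links then fade without releasing first end groups.”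

The flasks give 35.3%, 48.1%, 71.4% and 2.06%, in the same order, and Thursday's leads.

    first end groups + second end groups → links (k = 0.00400 M⁻¹ s⁻¹)
    second end groups + third end groups → links of the second sort (k = 0.00450 M⁻¹ s⁻¹)
    links → over-reaction product (k = 1.10 × 10⁻⁶ s⁻¹)
    2 first end groups → homo dimer (k = 1.50 × 10⁻⁷ M⁻¹ s⁻¹)

In Thursday's flask at 0.00539 d, second end groups are used by the step to links at 290 times the rate of the step to links of the second sort, and the half-life of links by their step to over-reaction product at 3.00 d is 7.3 d. Thursday's flask keeps 5.14% first end groups, so links made are 94.9%, and φ gives 72.0% against 71.4%. Left until 8.0 d, Thursday's flask reckons to 45.5% by φ, and it holds 44.4%.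

The numbers in the tables come from a simulation for an exercise, noise included.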